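**Plan**
- Retrosynthesis: cut the ester C–O bond between the C3 hydroxymethyl group and p-coumaric acid; trace the furan bond C3–C3a back to the C4–C4a bond of a flavanone; cut the flavanone C2–aryl bond to a chromone and an arylboronic acid; take the chromone back through an ortho-hydroxyacetophenone to dihydroconiferyl alcohol.
- Enabling feature: C3 of the dihydrofuran carries both the ring A carbon C3a and a one-carbon carboxyl-level substituent, while C2 holds O1 and ring B. This is a chroman-4-one in which ring A has moved from C4 to C3, so contracting the pyranone gives the furan ring, turns C4 into the exocyclic ester carbon and leaves C2 alone.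
- Forward order: acylation of ring A (Fries), closure of the pyranone (chromone), attachment of ring B at C2, six-to-five ring contraction, ester reduction, coumaroylation, desilylation.
- Stereochemistry: C2 (R) by ligand control in a palladium-catalysed conjugate addition; C3 by substrate control in the ring contraction (trans to the C2 aryl group); the E alkene comes with p-coumaric acid.

Key step: step 6

Assumption: 4-acetoxy-3-methoxyphenylboronic acid pinacol ester (6) is taken as a catalogue compound; otherwise it is one acetylation (Ac2O, pyridine) from 4-hydroxy-3-methoxyphenylboronic acid pinacol ester.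
Assumption: (S)-t-BuPyOx is taken to give the 2R flavanone, by analogy with the facial sense it shows with cyclic enones; if the sense were opposite, the (R)-ligand would be used with nothing else changed.
Remark: the trans ester 11 has the descriptors 2R,3R because the ester carbon outranks C2; reduction to the hydroxymethyl group makes C3 "S" with no change in geometry, so alcohol 14 and the target are 2R,3S.

Step 1
Reactants: 1 dihydroconiferyl alcohol
Product: 2 3-(4-acetoxy-3-methoxyphenyl)propyl acetate
Conditions: Ac2O, pyridine, DMAP (cat.), CH2Cl2, 0 °C to rt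
Reagents that add atoms: acetic anhydride, CC(=O)OC(C)=O
Why: DMAP-catalysed O-acetylation (nucleophilic acyl substitution) esterifies the phenol and the primary alcohol, which supplies the aryl ester for the Fries step and an acid-stable cap for the side chain.

Step 2
Reactants: 2 3-(4-acetoxy-3-methoxyphenyl)propyl acetate
Product: 3 3-(3-acetyl-4-hydroxy-5-methoxyphenyl)propyl acetate
Conditions: BF3·OEt2 (4 equiv, neat), 90 °C; then H2O/THF, 60 °C
Reagents that add atoms: none
Why: Fries rearrangement: the Lewis acid moves the phenolic acetyl group to the only free carbon ortho to the oxygen (para is blocked by the propyl chain), and BF3 should spare the aryl methyl ether and the alkyl acetate.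

Step 3
Reactants: 3 3-(3-acetyl-4-hydroxy-5-methoxyphenyl)propyl acetate
Product: 5 3-(8-methoxy-4-oxo-4H-chromen-6-yl)propyl acetate, via enaminone 4 (not isolated)
Conditions: Me2NCH(OMe)2, toluene, 100 °C; then conc. HCl, CH2Cl2, 40 °C
Reagents that add atoms: N,N-dimethylformamide dimethyl acetal, COC(OC)N(C)C
Why: Condensation of the methyl ketone with the amide acetal gives the E enaminone, and acid then drives intramolecular oxa-Michael addition of the phenol and loss of dimethylamine (addition–elimination), the standard enaminone route to 2,3-unsubstituted chromones.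

Step 4
Reactants: 6 4-acetoxy-3-methoxyphenylboronic acid pinacol ester
Product: 7 4-acetoxy-3-methoxyphenylboronic acid
Conditions: NaIO4, THF/H2O (4:1), rt; then 1 M HCl, rt
Reagents that add atoms: water, O
Why: Hydrolysis of the boronic ester is pulled to completion by periodate glycol cleavage of the released pinacol, which frees the boronic acid needed for transmetalation while the aryl acetate should survive the near-neutral to mildly acidic medium.

Step 5
Reactants: 5 3-(8-methoxy-4-oxo-4H-chromen-6-yl)propyl acetate; 7 4-acetoxy-3-methoxyphenylboronic acid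
Product: 8 (2R)-2-(4-acetoxy-3-methoxyphenyl)-6-(3-acetoxypropyl)-8-methoxychroman-4-one
Conditions: Pd(OCOCF3)2 (5 mol%), (S)-t-BuPyOx (6 mol%), NH4PF6 (30 mol%), H2O (5 equiv), ClCH2CH2Cl, 60 °C
Reagents that add atoms: none
Why: Catalytic asymmetric conjugate addition of an arylboronic acid to a chromone under cationic divalent palladium with a pyridine–oxazoline ligand (aryl transfer from boron, enantio-determining insertion of C2=C3, protonolysis of the palladium enolate) sets C2 by ligand control, and the base-free medium should neither open the flavanone nor cleave the acetates.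

Step 6
Reactants: 8 (2R)-2-(4-acetoxy-3-methoxyphenyl)-6-(3-acetoxypropyl)-8-methoxychroman-4-one
Product: 11 methyl (2R,3R)-2-(4-acetoxy-3-methoxyphenyl)-5-(3-acetoxypropyl)-7-methoxy-2,3-dihydro-1-benzofuran-3-carboxylate, via methyl enol ether 9 (not isolated), via trans-iodane 10 (not isolated)
Conditions: PhI(OAc)2 (1.2 equiv), conc. H2SO4 (cat.), HC(OMe)3, 0 °C to rt
Reagents that add atoms: trimethyl orthoformate, COC(OC)OC
Why: Acid and HC(OMe)3 convert the C4 ketone into the methyl enol ether 9, C3 of 9 attacks trivalent iodine on the face away from the C2 aryl group while methanol caps C4, and in the resulting 2,3-trans iodane 10 the equatorial C3–I bond lies antiperiplanar to the ring bond C4–C4a, so the ring A ipso carbon shifts from C4 to C3 as PhI departs and the dimethoxycarbenium ion left at C4 loses a methyl group to give the methyl ester. The closest known reaction type is the oxidative ring contraction of flavanones to methyl trans-2-aryl-2,3-dihydrobenzofuran-3-carboxylates by PhI(OAc)2 and H2SO4 in trimethyl orthoformate, a semipinacol-type 1,2-aryl shift. The dihydrofuran ring is closed by contraction of the pyranone and not by a new heteroatom bond: ipso attack of C4a on C3 (3-exo-tet, phenonium-type bridged transition state) forms C3–C3a while C4–C4a breaks, which turns C4 into the exocyclic carboxyl carbon. C2 is not involved and keeps the R configuration from step 5, while C3 is set by substrate control, because iodine enters anti to the C2 aryl group and the shift inverts C3, which places the ester trans to the aryl group (2R,3R). The step needs ring A to migrate in preference to a C2-to-C3 shift of ring B (isoflavone) and to elimination toward the flavone; this should be secured by the ketal-level oxygenation at C4, which stabilises the cation left by ring A, by the ortho oxygen O1 that makes ring A the better migrating group, and by the acetoxy group that makes ring B electron-poor and slows ionisation of the C2–O1 bond. Both acetates and both aryl methyl ethers should tolerate the acidic, anhydrous medium.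

Step 7
Reactants: 11 methyl (2R,3R)-2-(4-acetoxy-3-methoxyphenyl)-5-(3-acetoxypropyl)-7-methoxy-2,3-dihydro-1-benzofuran-3-carboxylate
Product: 12 methyl (2R,3R)-2-(4-hydroxy-3-methoxyphenyl)-5-(3-hydroxypropyl)-7-methoxy-2,3-dihydro-1-benzofuran-3-carboxylate
Conditions: K2CO3 (0.3 equiv), MeOH, 0 °C to rt; NH4Cl (aq.) quench
Reagents that add atoms: none
Why: Base-catalysed transesterification (Zemplén-type methanolysis) removes the aryl and the alkyl acetate as methyl acetate while exchange at the methyl ester is degenerate, and enolisation at C3 can only return the more stable trans isomer because C2 is not acidic.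

Step 8
Reactants: 12 methyl (2R,3R)-2-(4-hydroxy-3-methoxyphenyl)-5-(3-hydroxypropyl)-7-methoxy-2,3-dihydro-1-benzofuran-3-carboxylate
Product: 13 methyl (2R,3R)-2-[4-(tert-butyldimethylsilyloxy)-3-methoxyphenyl]-5-[3-(tert-butyldimethylsilyloxy)propyl]-7-methoxy-2,3-dihydro-1-benzofuran-3-carboxylate
Conditions: TBSCl (2.5 equiv), imidazole, DMF, rt
Reagents that add atoms: tert-butyldimethylsilyl chloride, CC(C)(C)[Si](C)(C)Cl
Why: Imidazole-promoted silylation (Corey conditions) caps the phenol and the primary alcohol with groups that should survive hydride reduction and carbodiimide coupling and leave together under fluoride, without touching the ester or either stereocentre.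

Step 9
Reactants: 13 methyl (2R,3R)-2-[4-(tert-butyldimethylsilyloxy)-3-methoxyphenyl]-5-[3-(tert-butyldimethylsilyloxy)propyl]-7-methoxy-2,3-dihydro-1-benzofuran-3-carboxylate
Product: 14 {(2R,3S)-2-[4-(tert-butyldimethylsilyloxy)-3-methoxyphenyl]-5-[3-(tert-butyldimethylsilyloxy)propyl]-7-methoxy-2,3-dihydro-1-benzofuran-3-yl}methanol
Conditions: i-Bu2AlH (2.5 equiv), CH2Cl2, −78 to 0 °C; KNaC4H4O6 (aq.) work-up
Reagents that add atoms: none
Why: Hydride reduction of the methyl ester by i-Bu2AlH gives the primary alcohol with the silyl ethers inert at low temperature, and no bond to C2 or C3 is broken, so the C3 descriptor changes from R to S only through the CIP priorities.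

Step 10
Reactants: 15 p-coumaric acid
Product: 17 (2E)-3-[4-(tert-butyldimethylsilyloxy)phenyl]prop-2-enoic acid, via silyl ester 16 (not isolated)
Conditions: TBSCl (2.3 equiv), imidazole, DMF, rt; then THF/H2O/AcOH, rt
Reagents that add atoms: tert-butyldimethylsilyl chloride, CC(C)(C)[Si](C)(C)Cl
Why: Silylation converts both the phenol and the acid, and the far more labile silyl ester is then hydrolysed selectively, which leaves the phenol masked so that it cannot compete in the esterification.

Step 11
Reactants: 14 {(2R,3S)-2-[4-(tert-butyldimethylsilyloxy)-3-methoxyphenyl]-5-[3-(tert-butyldimethylsilyloxy)propyl]-7-methoxy-2,3-dihydro-1-benzofuran-3-yl}methanol; 17 (2E)-3-[4-(tert-butyldimethylsilyloxy)phenyl]prop-2-enoic acid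
Product: 18 {(2R,3S)-2-[4-(tert-butyldimethylsilyloxy)-3-methoxyphenyl]-5-[3-(tert-butyldimethylsilyloxy)propyl]-7-methoxy-2,3-dihydro-1-benzofuran-3-yl}methyl (2E)-3-[4-(tert-butyldimethylsilyloxy)phenyl]prop-2-enoate
Conditions: EDC·HCl, DMAP, CH2Cl2, 0 °C to rt
Reagents that add atoms: none
Why: Steglich esterification: the carbodiimide activates acid 17 as its O-acylisourea and DMAP relays the acyl group to the unhindered primary alcohol, with the E alkene and both ring stereocentres unaffected.

Step 12
Reactants: 18 {(2R,3S)-2-[4-(tert-butyldimethylsilyloxy)-3-methoxyphenyl]-5-[3-(tert-butyldimethylsilyloxy)propyl]-7-methoxy-2,3-dihydro-1-benzofuran-3-yl}methyl (2E)-3-[4-(tert-butyldimethylsilyloxy)phenyl]prop-2-enoate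
Product: 19 [(2R,3S)-2-(4-hydroxy-3-methoxyphenyl)-5-(3-hydroxypropyl)-7-methoxy-2,3-dihydro-1-benzofuran-3-yl]methyl (2E)-3-(4-hydroxyphenyl)prop-2-enoate
Conditions: Bu4NF/AcOH (1:1, 4 equiv), THF, 0 °C to rt
Reagents that add atoms: none
Why: Fluoride-induced desilylation, driven by the strong Si–F bond, frees both phenols and the primary alcohol, and the acetic acid buffer keeps the phenols protonated so that the cinnamate ester and the benzylic C2–O1 bond are not exposed to phenoxide or basic fluoride.

**Compound list**

1 | dihydroconiferyl alcohol, 4-(3-hydroxypropyl)-2-methoxyphenol | COc1cc(CCCO)ccc1O | starting material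
2 | 3-(4-acetoxy-3-methoxyphenyl)propyl acetate | COc1cc(CCCOC(C)=O)ccc1OC(C)=O | intermediate
3 | 3-(3-acetyl-4-hydroxy-5-methoxyphenyl)propyl acetate | COc1cc(CCCOC(C)=O)cc(C(C)=O)c1O | intermediate
4 | 3-{3-[(2E)-3-(dimethylamino)prop-2-enoyl]-4-hydroxy-5-methoxyphenyl}propyl acetate | COc1cc(CCCOC(C)=O)cc(C(=O)/C=C/N(C)C)c1O | intermediate (not isolated)
5 | 3-(8-methoxy-4-oxo-4H-chromen-6-yl)propyl acetate | COc1cc(CCCOC(C)=O)cc2c(=O)ccoc12 | intermediate
6 | 4-acetoxy-3-methoxyphenylboronic acid pinacol ester | COc1cc(B2OC(C)(C)C(C)(C)O2)ccc1OC(C)=O | starting material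
7 | 4-acetoxy-3-methoxyphenylboronic acid | COc1cc(B(O)O)ccc1OC(C)=O | intermediate
8 | (2R)-2-(4-acetoxy-3-methoxyphenyl)-6-(3-acetoxypropyl)-8-methoxychroman-4-one | COc1cc([C@@H]2Oc3c(OC)cc(CCCOC(C)=O)cc3C(=O)C2)ccc1OC(C)=O | intermediate (key-step precursor)
9 | 3-[(2R)-2-(4-acetoxy-3-methoxyphenyl)-4,8-dimethoxy-2H-chromen-6-yl]propyl acetate | COc1cc([C@@H]2Oc3c(OC)cc(CCCOC(C)=O)cc3C(OC)=C2)ccc1OC(C)=O | intermediate (not isolated)
10 | 3-{(2S,3S)-2-(4-acetoxy-3-methoxyphenyl)-3-[acetoxy(phenyl)-λ3-iodanyl]-4,4,8-trimethoxychroman-6-yl}propyl acetate; iodine trans to the C2 aryl group, C2 geometry as in 8 (descriptor changed by priority only) | COc1cc([C@@H]2Oc3c(OC)cc(CCCOC(C)=O)cc3C(OC)(OC)[C@H]2I(OC(C)=O)c2ccccc2)ccc1OC(C)=O | intermediate (not isolated)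
11 | methyl (2R,3R)-2-(4-acetoxy-3-methoxyphenyl)-5-(3-acetoxypropyl)-7-methoxy-2,3-dihydro-1-benzofuran-3-carboxylate (trans) | COc1cc([C@@H]2Oc3c(OC)cc(CCCOC(C)=O)cc3[C@H]2C(=O)OC)ccc1OC(C)=O | intermediate (key-step product)
12 | methyl (2R,3R)-2-(4-hydroxy-3-methoxyphenyl)-5-(3-hydroxypropyl)-7-methoxy-2,3-dihydro-1-benzofuran-3-carboxylate | COc1cc([C@@H]2Oc3c(OC)cc(CCCO)cc3[C@H]2C(=O)OC)ccc1O | intermediate
13 | methyl (2R,3R)-2-[4-(tert-butyldimethylsilyloxy)-3-methoxyphenyl]-5-[3-(tert-butyldimethylsilyloxy)propyl]-7-methoxy-2,3-dihydro-1-benzofuran-3-carboxylate | COc1cc([C@@H]2Oc3c(OC)cc(CCCO[Si](C)(C)C(C)(C)C)cc3[C@H]2C(=O)OC)ccc1O[Si](C)(C)C(C)(C)C | intermediate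
14 | {(2R,3S)-2-[4-(tert-butyldimethylsilyloxy)-3-methoxyphenyl]-5-[3-(tert-butyldimethylsilyloxy)propyl]-7-methoxy-2,3-dihydro-1-benzofuran-3-yl}methanol | COc1cc([C@@H]2Oc3c(OC)cc(CCCO[Si](C)(C)C(C)(C)C)cc3[C@H]2CO)ccc1O[Si](C)(C)C(C)(C)C | intermediate
15 | p-coumaric acid, (2E)-3-(4-hydroxyphenyl)prop-2-enoic acid | OC(=O)/C=C/c1ccc(O)cc1 | starting material
16 | tert-butyldimethylsilyl (2E)-3-[4-(tert-butyldimethylsilyloxy)phenyl]prop-2-enoate | CC(C)(C)[Si](C)(C)OC(=O)/C=C/c1ccc(O[Si](C)(C)C(C)(C)C)cc1 | intermediate (not isolated)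
17 | (2E)-3-[4-(tert-butyldimethylsilyloxy)phenyl]prop-2-enoic acid | OC(=O)/C=C/c1ccc(O[Si](C)(C)C(C)(C)C)cc1 | intermediate
18 | {(2R,3S)-2-[4-(tert-butyldimethylsilyloxy)-3-methoxyphenyl]-5-[3-(tert-butyldimethylsilyloxy)propyl]-7-methoxy-2,3-dihydro-1-benzofuran-3-yl}methyl (2E)-3-[4-(tert-butyldimethylsilyloxy)phenyl]prop-2-enoate | COc1cc([C@@H]2Oc3c(OC)cc(CCCO[Si](C)(C)C(C)(C)C)cc3[C@H]2COC(=O)/C=C/c2ccc(O[Si](C)(C)C(C)(C)C)cc2)ccc1O[Si](C)(C)C(C)(C)C | intermediate
19 | [(2R,3S)-2-(4-hydroxy-3-methoxyphenyl)-5-(3-hydroxypropyl)-7-methoxy-2,3-dihydro-1-benzofuran-3-yl]methyl (2E)-3-(4-hydroxyphenyl)prop-2-enoate (CNP0202924.1) | COc1cc([C@@H]2Oc3c(OC)cc(CCCO)cc3[C@H]2COC(=O)/C=C/c2ccc(O)cc2)ccc1O | target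

**Step count and risks**

Total steps: 12. Longest linear sequence: 10 (steps 1, 2, 3, 5, 6, 7, 8, 9, 11, 12 from dihydroconiferyl alcohol); steps 4 and 10 prepare the two side fragments.

Step 6 (most at risk). What may go wrong: migration of ring B from C2 to C3 or dehydrogenation of the enol ether may compete with the ring A shift, and the acidic medium may erode the configuration at C2 through reversible opening of the pyranone. Fallback, from 8 back to the route at 12: the same C3–C3a bond is made by a carbene-type ring contraction instead of the iodane. Ketone 8 would be trifluoroacetylated at C3 (LiN(SiMe3)2, CF3CO2CH2CF3, THF, −78 °C) to 3-[(2R)-2-(4-acetoxy-3-methoxyphenyl)-8-methoxy-4-oxo-3-(trifluoroacetyl)chroman-6-yl]propyl acetate F1. Deacylative diazo transfer (MsN3, Et3N, MeCN/H2O) would then give the 3-diazo-4-chromanone 3-[(2S)-2-(4-acetoxy-3-methoxyphenyl)-3-diazo-8-methoxy-4-oxochroman-6-yl]propyl acetate F2 (C2 geometry unchanged). Irradiation at 365 nm in MeOH should trigger a Wolff rearrangement in which ring A moves from C4 to the carbene carbon C3 and methanol traps the ketene. The expected product is ester 11 together with its C3 epimer, methyl (2R,3S)-2-(4-acetoxy-3-methoxyphenyl)-5-(3-acetoxypropyl)-7-methoxy-2,3-dihydro-1-benzofuran-3-carboxylate F3. Treating the mixture with K2CO3 in MeOH, as in step 7 but for longer, should equilibrate C3 to trans and remove both acetates, converging on 12.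

Step 5. What may go wrong: poor facial selectivity with the 8-methoxychromone, or slow aryl transfer from the oxygenated boronic acid. Fallback, from 5 and 7 back to the route at 8: asymmetric induction is replaced by kinetic resolution. An achiral catalyst (Pd(OCOCF3)2, 2,2'-bipyridine, aqueous ClCH2CH2Cl, 60 °C) would give racemic 2-(4-acetoxy-3-methoxyphenyl)-6-(3-acetoxypropyl)-8-methoxychroman-4-one F4. Asymmetric transfer hydrogenation ([RhCl2Cp*]2 with the TsDPEN enantiomer that reduces the 2S ketone faster, HCO2H/Et3N, EtOAc, rt) should convert the unwanted enantiomer into 3-[(2S,4S)-2-(4-acetoxy-3-methoxyphenyl)-4-hydroxy-8-methoxychroman-6-yl]propyl acetate F5 and leave (2R)-ketone 8, which is separated by chromatography.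

Step 2. What may go wrong: cleavage of the methyl ether next to the phenol, or incomplete acyl migration under the Lewis acid. Fallback, from 1 back to the route at 3: the acetyl group is introduced by cross-coupling instead of acyl migration. Bromination of 1 ortho to the free phenol (NBS, MeCN, 0 °C) would give 2-bromo-4-(3-hydroxypropyl)-6-methoxyphenol F6. Stille coupling with tributyl(1-ethoxyvinyl)stannane (PdCl2(PPh3)2, toluene, 100 °C) would give 2-(1-ethoxyethenyl)-4-(3-hydroxypropyl)-6-methoxyphenol F7, and 1 M HCl in THF would hydrolyse it to 1-[2-hydroxy-5-(3-hydroxypropyl)-3-methoxyphenyl]ethanone F8. Selective acetylation of the primary alcohol (Ac2O, 1.05 equiv, pyridine, CH2Cl2, 0 °C; the chelated phenol should stay free) would then deliver 3.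

**Further compounds**

F1 | step 6 | 3-[(2R)-2-(4-acetoxy-3-methoxyphenyl)-8-methoxy-4-oxo-3-(trifluoroacetyl)chroman-6-yl]propyl acetate | COc1cc([C@@H]2Oc3c(OC)cc(CCCOC(C)=O)cc3C(=O)C2C(=O)C(F)(F)F)ccc1OC(C)=O
F2 | step 6 | 3-[(2S)-2-(4-acetoxy-3-methoxyphenyl)-3-diazo-8-methoxy-4-oxochroman-6-yl]propyl acetate | COc1cc([C@@H]2Oc3c(OC)cc(CCCOC(C)=O)cc3C(=O)C2=[N+]=[N-])ccc1OC(C)=O
F3 | step 6 | methyl (2R,3S)-2-(4-acetoxy-3-methoxyphenyl)-5-(3-acetoxypropyl)-7-methoxy-2,3-dihydro-1-benzofuran-3-carboxylate (cis) | COc1cc([C@@H]2Oc3c(OC)cc(CCCOC(C)=O)cc3[C@@H]2C(=O)OC)ccc1OC(C)=O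
F4 | step 5 | racemic 2-(4-acetoxy-3-methoxyphenyl)-6-(3-acetoxypropyl)-8-methoxychroman-4-one | COc1cc(C2Oc3c(OC)cc(CCCOC(C)=O)cc3C(=O)C2)ccc1OC(C)=O
F5 | step 5 | 3-[(2S,4S)-2-(4-acetoxy-3-methoxyphenyl)-4-hydroxy-8-methoxychroman-6-yl]propyl acetate | COc1cc([C@H]2Oc3c(OC)cc(CCCOC(C)=O)cc3[C@@H](O)C2)ccc1OC(C)=O
F6 | step 2 | 2-bromo-4-(3-hydroxypropyl)-6-methoxyphenol | COc1cc(CCCO)cc(Br)c1O
F7 | step 2 | 2-(1-ethoxyethenyl)-4-(3-hydroxypropyl)-6-methoxyphenol | CCOC(=C)c1cc(CCCO)cc(OC)c1O
F8 | step 2 | 1-[2-hydroxy-5-(3-hydroxypropyl)-3-methoxyphenyl]ethanone | COc1cc(CCCO)cc(C(C)=O)c1O
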